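I wanted to know how much faster the flask makes product, at the moment 10 % of its substrate is converted, when more free catalyst is charged.

| flask | substrate | partner | free catalyst | remark |
|---|---|---|---|---|
| Thursday's | 0.42 M | 0.30 equiv | 2.5 mol% | run made earlier |
| Tuesday's | 0.42 M | 0.45 equiv | 2.5 mol% | run made earlier |
| flask | 0.42 M | 0.600 equiv | 2.5 mol% |  |

- factor on the rate of making product when 10 % of the substrate are converted if free catalyst is charged twice over
- factor on the rate when 10 % of the substrate are converted if free catalyst is charged at 25 mol% instead

- what is bound to the catalyst counts as converted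
- no earlier run changes the charge of free catalyst; that part of a forecast is a guess

| run | time / h | product / % | substrate / % |
|---|---|---|---|
| Thursday's | 10.0 | 8.0 | 90.0 |
| Thursday's | 20.0 | 11.8 | 85.3 |
| Thursday's | 30.0 | 13.4 | 85.1 |
| Thursday's | 40.0 | 13.0 | 83.7 |
| Tuesday's | 5.00 | 6.3 | 92.4 |
| Tuesday's | 15.0 | 14.6 | 83.3 |
| Tuesday's | 25.0 | 17.7 | 80.1 |
| Tuesday's | 40.0 | 19.6 | 78.2 |

(readings scatter by 0.3 percentage points)

I counted turns first. Let n be the substrate converted at that mark per catalyst charged: n is 4.00 at 2.5 mol%, 2.00 at double the charge and 0.400 at 25 mol%. Held substrate is part of the converted substrate, so at 25 mol% the held share of the catalyst is at most 0.400.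

Then I read the tables. Thursday's first row sits at the mark, and its substrate and product columns leave 2.00 % unaccounted. I took this as substrate held on the catalyst, a reading of 80.0 % of the catalyst, with each reading scattering by 0.3 percentage points. The last rows give product per equivalent of partner: 0.433 on Thursday and 0.436 on Tuesday. So I put the flask's plateau near 26.1 %, and I took the rate as held catalyst times the room left below that plateau.

At double the charge, the count of 2.00 is higher than that share, so I kept the share, which puts twice as much substrate on the catalyst and leaves less product at the mark; this gives a factor of 2.22. At 25 mol%, n is lower than that share, so I let all the converted substrate be held and no product be made, which gives 7.21.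

The forecast said 2.2 and 6, the second on the ground that “binding alone nearly supplies the 10%”; its second figure is lower than mine.

The simulation gave 2.28 and 5.50.

    catalyst intermediate A → spent catalyst (k = 5.90 × 10⁻⁶ s⁻¹)
    partner + catalyst intermediate A → catalyst intermediate B (k = 0.00220 L mol⁻¹ s⁻¹)
    catalyst intermediate B → free catalyst + product (k = 0.00120 s⁻¹)
    substrate + free catalyst ⇌ catalyst intermediate A (K = 10.0 L mol⁻¹, k = 0.00130 L mol⁻¹ s⁻¹)
    partner → decomposed reagent (k = 1.30 × 10⁻⁵ s⁻¹)

At 25 mol%, catalyst intermediate A was 29.6 % of the catalyst at the mark, under the count of 0.400, while in the flask, with a count of 4.00, free catalyst was 41.5 % of the catalyst at the mark. Partner was the flask's limiting reagent: at 50.0 h it went to decomposed reagent 1.5 times as fast as into catalyst intermediate B, with 1.5 % of its charge left beside 72 % of the substrate.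

The runs come from a simulation on assumed constants; scatter was added.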